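**Retrosynthetic overview**
1. Target 19 ⇒ hydroxy lactone 16 + (2S)-2-methylbutanoic acid 17 (ester C–O).
2. 16 ⇒ acrylate 15 (lactone C–C bond by Rauhut–Currier cyclisation; the lactone ring is closed last) ⇒ triol 12 + acrylic acid 13 (C–O bond with inversion).
3. 12 ⇒ dienone 11 (syn-dihydroxylation) ⇒ 9 (C-methylation) ⇒ 8 (dehydrogenation).
4. 8 ⇒ six-membered dienol 5 by one-carbon ring expansion with a zinc carbenoid, ended by oxygen transfer to the ring-expanded enolate (the seven-membered carbocycle is formed here, before the lactone).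
5. 5 ⇒ cyclohex-2-en-1-one 1 + (E)-but-2-enal 2 (Morita–Baylis–Hillman reaction, then oxidation).

Assumption: of the two antipodes of (camphorylsulfonyl)oxaziridine, the one that gives (S)-8 is used; the facial sense is to be established on the first run.
Assumption: species bound to a catalyst inside a catalytic cycle (steps 1, 6 and 8) are not numbered.

**Step 1**
Reactants: 1 cyclohex-2-en-1-one; 2 (E)-but-2-enal
Product: 3 rac-2-[(E)-1-hydroxybut-2-en-1-yl]cyclohex-2-en-1-one
Conditions: DMAP (10 mol%), MgI2 (10 mol%), TMEDA (10 mol%), MeOH, rt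
Reagents that add atoms: none
Why: Morita–Baylis–Hillman reaction, in which the nucleophilic catalyst adds 1,4 to the enone, the enolate adds 1,2 to the enal carbonyl and β-elimination restores the enone, giving a racemic carbinol centre that is erased in step 2.

**Step 2**
Reactants: 3 rac-2-[(E)-1-hydroxybut-2-en-1-yl]cyclohex-2-en-1-one
Product: 5 2-[(E)-but-2-enoyl]cyclohexa-1,3-dien-1-ol, via enedione tautomer 4 (not isolated)
Conditions: Dess–Martin periodinane (1.2 equiv), CH2Cl2, 0 °C → rt; aq Na2S2O3/NaHCO3 wash; then Et3N (10 mol%), CH2Cl2, rt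
Reagents that add atoms: none
Why: Dess–Martin oxidation of the bis-allylic alcohol gives enedione 4, whose acidic γ-hydrogens let catalytic Et3N tautomerise it to the conjugated, hydrogen-bonded dienol 5 (the enol form of the β-diketone), the form needed for zinc enolate formation.

**Step 3**
Reactants: 5 2-[(E)-but-2-enoyl]cyclohexa-1,3-dien-1-ol
Product: 8 (3S)-3-[(E)-but-2-enoyl]-3-hydroxycyclohept-4-en-1-one, via zinc cyclopropanolate 6 (not isolated), via ring-expanded zinc enolate 7 (not isolated)
Conditions: Et2Zn (2.3 equiv), CH2I2 (1.3 equiv), CH2Cl2, 0 °C; then (camphorylsulfonyl)oxaziridine (2.5 equiv of whichever enantiomer delivers 3S, the excess also destroys residual C–Zn species), −40 → 0 °C; aq NH4Cl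
Reagents that add atoms: diiodomethane, ICI; (camphorylsulfonyl)oxaziridine (configuration not encoded in the SMILES), CC1(C)C2CCC13CS(=O)(=O)N4OC34C2
Why: Proposed new method: Et2Zn turns 5 into its zinc dienolate, EtZnCH2I alkylates the central carbon, the β-zincio ketone closes onto the more electrophilic non-conjugated ring carbonyl to give cyclopropanolate 6, fragmentation of its C1–C6 bond (a formal 1,2-acyl shift) expands the ring to the acyl-stabilised zinc dienolate 7, and the chiral N-sulfonyloxaziridine then transfers oxygen to one face of the prochiral α-carbon (α rather than γ, as usual for metal dienolates) to set C3 as S; the closest known reactions are the zinc-carbenoid chain extension and ring expansion of β-keto esters with electrophile trapping (Zercher type) and the Davis asymmetric enolate hydroxylation, which have not been combined or shown on a cyclic dienolic β-diketone.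

**Step 4**
Reactants: 8 (3S)-3-[(E)-but-2-enoyl]-3-hydroxycyclohept-4-en-1-one
Product: 9 (6S)-6-[(E)-but-2-enoyl]-6-hydroxycyclohepta-2,4-dien-1-one
Conditions: IBX (2.0 equiv), 4-methoxypyridine N-oxide (2.0 equiv), DMSO, 25 °C
Reagents that add atoms: none
Why: IBX dehydrogenation of a ketone (Nicolaou type), in which the ring ketone enolises towards C7, IBX oxidises the enol and loss of the allylic C6–H places the new C=C in conjugation with both the carbonyl and C4=C5, while the C2 side cannot desaturate because C3 is quaternary and no stereocentre is touched.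

**Step 5**
Reactants: 9 (6S)-6-[(E)-but-2-enoyl]-6-hydroxycyclohepta-2,4-dien-1-one
Product: 11 (6R,7R)-6-[(E)-but-2-enoyl]-6-hydroxy-7-methylcyclohepta-2,4-dien-1-one, via dilithium dianion 10 (not isolated)
Conditions: LiHMDS (2.2 equiv), THF, −78 °C; MeI (1.5 equiv), −78 → −50 °C; AcOH, −78 °C
Reagents that add atoms: iodomethane, CI
Why: Kinetic α′-alkylation of a chelated alkoxide–enolate dianion (Fráter–Seebach type), in which C7 is the only enolisable ring position of the dienone, methyl iodide enters anti to the bulky crotonoyl group (cis to the alkoxide) to give 7R, and this α-keto centre stays epimerisable so that the same, thermodynamically preferred trans-methyl/acyl isomer is reached in any case (C6 is unchanged in space and its descriptor goes from S to R only through CIP priorities).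

**Step 6**
Reactants: 11 (6R,7R)-6-[(E)-but-2-enoyl]-6-hydroxy-7-methylcyclohepta-2,4-dien-1-one
Product: 12 (4S,5S,6S,7R)-6-[(E)-but-2-enoyl]-4,5,6-trihydroxy-7-methylcyclohept-2-en-1-one
Conditions: OsO4 (2 mol%), NMO (1.1 equiv), acetone–H2O (8:1), 0 °C
Reagents that add atoms: 4-methylmorpholine N-oxide, C[N+]1([O-])CCOCC1; water, O
Why: Upjohn syn-dihydroxylation, in which electrophilic OsO4 attacks the electron-richer γ,δ-alkene of the dienone rather than either α,β-unsaturated C=C and adds anti to the pseudo-axial allylic C6–OH (Kishi's rule), setting C4 and C5 (both S) on the face that carries the crotonoyl group.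

**Step 7**
Reactants: 12 (4S,5S,6S,7R)-6-[(E)-but-2-enoyl]-4,5,6-trihydroxy-7-methylcyclohept-2-en-1-one; 13 prop-2-enoic acid
Product: 15 (1R,5R,6S,7S)-6-[(E)-but-2-enoyl]-6,7-dihydroxy-5-methyl-4-oxocyclohept-2-en-1-yl prop-2-enoate, via alkoxyphosphonium acrylate 14 (not isolated)
Conditions: PPh3 (1.3 equiv), DIAD (1.3 equiv), THF, 0 °C → rt, BHT (trace)
Reagents that add atoms: none
Why: Mitsunobu esterification, in which the less hindered allylic C4–OH is activated as oxyphosphonium 14 and displaced by acrylate in an SN2 step with inversion (C4 from S to R), while the neopentyl-type C5–OH and the tertiary C6–OH cannot be displaced.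

**Step 8**
Reactants: 15 (1R,5R,6S,7S)-6-[(E)-but-2-enoyl]-6,7-dihydroxy-5-methyl-4-oxocyclohept-2-en-1-yl prop-2-enoate
Product: 16 (3aS,6R,7S,8S,8aR)-7-[(E)-but-2-enoyl]-7,8-dihydroxy-6-methyl-3-methylideneoctahydro-2H-cyclohepta[b]furan-2,5-dione
Conditions: PMe3 (30 mol%), t-AmOH, rt
Reagents that add atoms: none
Why: Intramolecular Rauhut–Currier reaction, in which PMe3 adds to the unsubstituted acrylate, the resulting α-carbanion attacks the enone β-carbon 5-exo from the face of its own tether, which fixes the cis ring fusion (C3a as S), and proton transfer with loss of PMe3 leaves the α-methylene lactone.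

**Step 9**
Reactants: 16 (3aS,6R,7S,8S,8aR)-7-[(E)-but-2-enoyl]-7,8-dihydroxy-6-methyl-3-methylideneoctahydro-2H-cyclohepta[b]furan-2,5-dione; 17 (2S)-2-methylbutanoic acid
Product: 19 (3aS,6R,7S,8S,8aR)-7-[(E)-but-2-enoyl]-7-hydroxy-6-methyl-3-methylidene-2,5-dioxooctahydro-2H-cyclohepta[b]furan-8-yl (2S)-2-methylbutanoate, via O-acylisourea 18 (not isolated)
Conditions: DCC (1.5 equiv), DMAP (0.2 equiv), CH2Cl2, 0 °C → rt
Reagents that add atoms: none
Why: Steglich esterification, in which the DMAP-activated acyl group acylates the secondary C8–OH while the tertiary C7–OH is inert, the acid stereocentre is not touched, and material of the minor enantiomeric series from step 3 becomes a separable diastereomer here.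

**Compound list**
1 | cyclohex-2-en-1-one | O=C1C=CCCC1 | starting material
2 | (E)-but-2-enal (crotonaldehyde) | C/C=C/C=O | starting material
3 | rac-2-[(E)-1-hydroxybut-2-en-1-yl]cyclohex-2-en-1-one | C/C=C/C(O)C1=CCCCC1=O | intermediate
4 | 2-[(E)-but-2-enoyl]cyclohex-2-en-1-one (enedione tautomer, not isolated) | C/C=C/C(=O)C1=CCCCC1=O | intermediate
5 | 2-[(E)-but-2-enoyl]cyclohexa-1,3-dien-1-ol (chelated dienol form of 2-[(E)-but-2-enoyl]cyclohex-3-en-1-one) | C/C=C/C(=O)C1=C(O)CCC=C1 | intermediate
6 | ethylzinc rac-6-[(E)-but-2-enoyl]bicyclo[4.1.0]hept-4-en-1-olate (cis-fused cyclopropanolate, not isolated) | CC[Zn]OC12CCC=CC1(C2)C(=O)/C=C/C | intermediate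
7 | ethylzinc enolate of 3-[(E)-but-2-enoyl]cyclohept-4-en-1-one (exocyclic enolate at C3, ring ketone intact, not isolated) | C/C=C/C(O[Zn]CC)=C1CC(=O)CCC=C1 | intermediate
8 | (3S)-3-[(E)-but-2-enoyl]-3-hydroxycyclohept-4-en-1-one | O=C1C[C@@](O)(C(=O)/C=C/C)C=CCC1 | intermediate
9 | (6S)-6-[(E)-but-2-enoyl]-6-hydroxycyclohepta-2,4-dien-1-one | O=C1C[C@@](O)(C(=O)/C=C/C)C=CC=C1 | intermediate
10 | dilithium salt of 9 (C6 alkoxide and C1–C7 enolate, not isolated) | [Li]OC1=C[C@@](O[Li])(C(=O)/C=C/C)C=CC=C1 | intermediate
11 | (6R,7R)-6-[(E)-but-2-enoyl]-6-hydroxy-7-methylcyclohepta-2,4-dien-1-one (methyl trans to the crotonoyl group) | O=C1[C@H](C)[C@@](O)(C(=O)/C=C/C)C=CC=C1 | intermediate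
12 | (4S,5S,6S,7R)-6-[(E)-but-2-enoyl]-4,5,6-trihydroxy-7-methylcyclohept-2-en-1-one (4-OH and 5-OH cis to each other and trans to 6-OH) | O=C1[C@H](C)[C@@](O)(C(=O)/C=C/C)[C@@H](O)[C@@H](O)C=C1 | intermediate
13 | prop-2-enoic acid (acrylic acid) | C=CC(=O)O | starting material
14 | C4-oxytriphenylphosphonium salt of 12 with acrylate counter-ion (not isolated) | O=C1[C@H](C)[C@@](O)(C(=O)/C=C/C)[C@@H](O)[C@@H](O[P+](c2ccccc2)(c2ccccc2)c2ccccc2)C=C1.[O-]C(=O)C=C | intermediate
15 | (1R,5R,6S,7S)-6-[(E)-but-2-enoyl]-6,7-dihydroxy-5-methyl-4-oxocyclohept-2-en-1-yl prop-2-enoate | O=C1[C@H](C)[C@@](O)(C(=O)/C=C/C)[C@@H](O)[C@H](OC(=O)C=C)C=C1 | intermediate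
16 | (3aS,6R,7S,8S,8aR)-7-[(E)-but-2-enoyl]-7,8-dihydroxy-6-methyl-3-methylideneoctahydro-2H-cyclohepta[b]furan-2,5-dione (cis-fused α-methylene-γ-butyrolactone on the cycloheptanone) | C=C1C(=O)O[C@@H]2[C@H]1CC(=O)[C@H](C)[C@@](O)(C(=O)/C=C/C)[C@H]2O | intermediate
17 | (2S)-2-methylbutanoic acid | CC[C@H](C)C(=O)O | starting material
18 | O-[(2S)-2-methylbutanoyl]-N,N'-dicyclohexylisourea (not isolated) | CC[C@H](C)C(=O)OC(=NC1CCCCC1)NC1CCCCC1 | intermediate
19 | (3aS,6R,7S,8S,8aR)-7-[(E)-but-2-enoyl]-7-hydroxy-6-methyl-3-methylidene-2,5-dioxooctahydro-2H-cyclohepta[b]furan-8-yl (2S)-2-methylbutanoate | C=C1C(=O)O[C@@H]2[C@H]1CC(=O)[C@H](C)[C@@](O)(C(=O)/C=C/C)[C@H]2OC(=O)[C@@H](C)CC | target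

**Step count and risks**
Total: 9 steps. Longest linear sequence: 9 steps (1 → 19).

The three steps most likely to fail:

Step 3 (proposed tandem ring expansion and oxygenation). The homoenolate may close onto the crotonoyl carbonyl instead of the ring carbonyl. The zinc dienolate may take oxygen at the γ-carbon. The zinc enolate may be too unreactive towards the oxaziridine or give low ee. Fallback, from 5 back to 8, with known chemistry: 5 is homologated under the established zinc-carbenoid conditions (Et2Zn, CH2I2, CH2Cl2) but quenched with aqueous NH4Cl, which gives rac-3-[(E)-but-2-enoyl]cyclohept-4-en-1-one F1. Its doubly activated C3–H is removed with KHMDS in THF at −78 °C to give the potassium dienolate of F1 F2. This preformed enolate is hydroxylated with the appropriate hand of the same oxaziridine (Davis asymmetric enolate hydroxylation) to give 8.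

Step 5 (C-methylation of the unprotected β-hydroxy dienone). The dianion may undergo retro-aldol cleavage or O-methylation, and 9 and 11 can lose water to a tropone.

Step 7 (Mitsunobu reaction on the free triol). The cis-diol can form a phosphorane, elimination can compete, and site selectivity between C4–OH and C5–OH is not certain. Fallback, from 12 back to 15: the allylic C4–OH is sulfonylated selectively (MsCl, 2,4,6-collidine, CH2Cl2, −20 °C) to (1S,5R,6S,7S)-6-[(E)-but-2-enoyl]-6,7-dihydroxy-5-methyl-4-oxocyclohept-2-en-1-yl methanesulfonate F3. The mesylate is displaced with inversion by caesium prop-2-enoate F4 (from 13 and Cs2CO3; 18-crown-6, toluene, rt) to give 15.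

**Further compounds**
F1 | step 3 | rac-3-[(E)-but-2-enoyl]cyclohept-4-en-1-one | O=C1CC(C(=O)/C=C/C)C=CCC1
F2 | step 3 | potassium dienolate of F1 (exocyclic enolate at C3) | C/C=C/C(O[K])=C1CC(=O)CCC=C1
F3 | step 7 | (1S,5R,6S,7S)-6-[(E)-but-2-enoyl]-6,7-dihydroxy-5-methyl-4-oxocyclohept-2-en-1-yl methanesulfonate | O=C1[C@H](C)[C@@](O)(C(=O)/C=C/C)[C@@H](O)[C@@H](OS(C)(=O)=O)C=C1
F4 | step 7 | caesium prop-2-enoate | [Cs+].[O-]C(=O)C=C
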